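The route rests on cutting the bond between C2 of the γ-pyranone ring and C1′ of the pentasubstituted B ring. The key step exploits the C2–H of the chromone, the sp2 C–H flanked by ring oxygen O1 and vinylogous to the C4 carbonyl. A TMP–zinc amide removes it, reversing the native electrophilic character of C2, and the resulting 2-zincated 5,6,7,8-tetramethoxychromone is cross-coupled in the same flask (Negishi) with an iodoarene that already carries all four B-ring oxygens, the 3′-OH masked as a pivalate. One operation thus delivers the complete flavone skeleton from a C2-unsubstituted chromone and 3-iodo-2,5,6-trimethoxyphenyl pivalate; ester cleavage finishes the synthesis.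

Key step: step 5

Remark: the target has no stereocentre and no configurationally stable axis, so it is achiral and no stereocontrol is needed; acetophenone 7 is taken as a catalogue compound.

Step 1
Reactants: 1 1,2,4-trimethoxybenzene
Product: 4 2,3,6-trimethoxyphenol, via aryllithium 2 (not isolated), via arylboronate 3 (not isolated)
Conditions: n-BuLi, THF, 0 °C to rt; B(OMe)3, −78 °C to rt; 30% H2O2, AcOH, 0 °C to rt
Reagents that add atoms: hydrogen peroxide (OO)
Why: Directed ortho-metalation should lithiate the C3–H of 1, the only C–H lying between two methoxy groups, and borylation followed by boronate oxidation (1,2-aryl shift from boron to oxygen) places the hydroxyl at that carbon.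

Step 2
Reactants: 4 2,3,6-trimethoxyphenol
Product: 5 2,3,6-trimethoxyphenyl pivalate
Conditions: PivCl, Et3N, DMAP (cat.), CH2Cl2, 0 °C to rt
Reagents that add atoms: pivaloyl chloride (CC(C)(C)C(=O)Cl)
Why: DMAP-catalysed O-acylation of the hindered phenol should give the pivalate, which masks the acidic OH for the organozinc step and turns this oxygen into a poor donor for step 3.

Step 3
Reactants: 5 2,3,6-trimethoxyphenyl pivalate
Product: 6 3-iodo-2,5,6-trimethoxyphenyl pivalate
Conditions: NIS, TFA (cat.), MeCN, rt
Reagents that add atoms: N-iodosuccinimide (O=C1CCC(=O)N1I)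
Why: Electrophilic aromatic iodination should take the free position that is ortho to the 6-OMe and para to the 2-OMe, since the neighbouring free position is para only to the twisted, electron-poor pivaloyloxy group.

Step 4
Reactants: 7 2′-hydroxy-3′,4′,5′,6′-tetramethoxyacetophenone
Product: 9 5,6,7,8-tetramethoxychromone, via enaminone 8 (not isolated)
Conditions: DMF-DMA, toluene, 100 °C; evaporate; conc. HCl, CH2Cl2, rt
Reagents that add atoms: N,N-dimethylformamide dimethyl acetal (COC(OC)N(C)C)
Why: Enaminone formation at the methyl ketone followed by acid-promoted intramolecular addition–elimination (oxa-Michael addition of the phenol, loss of dimethylamine) is the standard chromone synthesis and leaves C2 and C3 unsubstituted.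

Step 5
Reactants: 9 5,6,7,8-tetramethoxychromone; 6 3-iodo-2,5,6-trimethoxyphenyl pivalate
Product: 11 3-(5,6,7,8-tetramethoxy-4-oxo-4H-chromen-2-yl)-2,5,6-trimethoxyphenyl pivalate, via C2-zincated chromone 10 (not isolated)
Conditions: 9 (1.3 equiv), TMPZnCl·LiCl (1.2 equiv), THF, 25 °C; then 6 (1.0 equiv), Pd(OAc)2 (2 mol %), SPhos (4 mol %), 50 °C
Reagents that add atoms: none
Why: TMPZnCl·LiCl removes the most acidic proton of 9, the C2–H of the pyranone ring (sp2 C–H on the carbon bound to O1 and vinylogous to the C4 carbonyl), to give 2-zincated chromone 10, which unlike a 2-lithio species should not ring-open; Pd(0)/SPhos then inserts into the C–I bond of 6, and transmetalation from zinc followed by reductive elimination forms the C2–C1′ bond. The closest known reaction type is the regioselective TMP-zinc metalation of chromones at C2 followed by Negishi arylation to flavones. No ring is closed and no stereocentre arises, the product being achiral. The step needs metalation at C2 and not at C3, which the Lewis-acid-free mono-amide base at 25 °C should secure because C3 metalation depends on a strong Lewis acid bound to the carbonyl, and it needs a single coupling site on the B ring, which the lone C–I bond fixes. The pivalate should survive because 9 is used in slight excess over the base, so no zinc amide remains when 6 is added, and heteroarylzinc chlorides do not attack hindered aryl esters.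

Step 6
Reactants: 11 3-(5,6,7,8-tetramethoxy-4-oxo-4H-chromen-2-yl)-2,5,6-trimethoxyphenyl pivalate
Product: 12 agehoustin C
Conditions: NaOMe, MeOH–THF, 0 °C to rt; then AcOH
Reagents that add atoms: none
Why: Methoxide-mediated transesterification of the aryl pivalate should release the phenoxide, a good leaving group, while the methyl ethers and the flavone core are inert to NaOMe at room temperature.

Compound list
1 | 1,2,4-trimethoxybenzene | COc1ccc(OC)c(OC)c1 | starting material
2 | 2,3,6-trimethoxyphenyllithium | [Li]c1c(OC)ccc(OC)c1OC | intermediate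
3 | dimethyl (2,3,6-trimethoxyphenyl)boronate | COB(OC)c1c(OC)ccc(OC)c1OC | intermediate
4 | 2,3,6-trimethoxyphenol | COc1ccc(OC)c(O)c1OC | intermediate
5 | 2,3,6-trimethoxyphenyl pivalate | COc1ccc(OC)c(OC(=O)C(C)(C)C)c1OC | intermediate
6 | 3-iodo-2,5,6-trimethoxyphenyl pivalate | COc1cc(I)c(OC)c(OC(=O)C(C)(C)C)c1OC | intermediate
7 | 2′-hydroxy-3′,4′,5′,6′-tetramethoxyacetophenone | CC(=O)c1c(O)c(OC)c(OC)c(OC)c1OC | starting material
8 | (E)-3-(dimethylamino)-1-(2-hydroxy-3,4,5,6-tetramethoxyphenyl)prop-2-en-1-one | CN(C)/C=C/C(=O)c1c(O)c(OC)c(OC)c(OC)c1OC | intermediate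
9 | 5,6,7,8-tetramethoxy-4H-chromen-4-one (5,6,7,8-tetramethoxychromone) | COc1c(OC)c(OC)c2occc(=O)c2c1OC | intermediate
10 | (5,6,7,8-tetramethoxy-4-oxo-4H-chromen-2-yl)zinc chloride, LiCl complex | COc1c(OC)c(OC)c2oc([Zn]Cl)cc(=O)c2c1OC | intermediate
11 | 3-(5,6,7,8-tetramethoxy-4-oxo-4H-chromen-2-yl)-2,5,6-trimethoxyphenyl pivalate (agehoustin C 3′-O-pivalate) | COc1cc(-c2cc(=O)c3c(OC)c(OC)c(OC)c(OC)c3o2)c(OC)c(OC(=O)C(C)(C)C)c1OC | intermediate
12 | agehoustin C, 2-(3-hydroxy-2,4,5-trimethoxyphenyl)-5,6,7,8-tetramethoxy-4H-chromen-4-one | COc1cc(-c2cc(=O)c3c(OC)c(OC)c(OC)c(OC)c3o2)c(OC)c(O)c1OC | target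

Total step count: 6
Longest linear sequence: 5 steps (steps 1, 2, 3, 5, 6)

Steps most likely to fail

Step 5. Metalation could be diverted to C3 if the C4 carbonyl and the 5-OMe chelate a metal ion. Cross-coupling of the hindered, electron-rich iodide could also be slow enough for protodemetalation or homocoupling to compete. The fallback sets out from 6 (with 9) and comes back at 11. Iodide 6 is borylated with tetrahydroxydiboron (XPhos-Pd-G2, KOAc, EtOH, 80 °C) to [3-(pivaloyloxy)-2,4,5-trimethoxyphenyl]boronic acid F1. F1 is added to chromone 9 in a Pd(II)- or Rh(I)-catalysed conjugate addition (for example Pd(TFA)2/2,2′-bipyridine, aqueous medium, 60 °C) to give the racemic flavanone 3-(5,6,7,8-tetramethoxy-4-oxochroman-2-yl)-2,5,6-trimethoxyphenyl pivalate F2. Dehydrogenation of F2 with DDQ in refluxing dioxane should give 11.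

Step 3. Iodination could occur at the other free ring position (para to the pivaloyloxy group), or twice. The fallback sets out from 1 and comes back at 6, using a silyl placeholder so that the iodine position is fixed by ipso-substitution. Bromination of 1 (NBS, MeCN) at the position para to the 2-OMe gives 1-bromo-2,4,5-trimethoxybenzene F3. Bromine–lithium exchange (n-BuLi, THF, −78 °C) and TMSCl give trimethyl(2,4,5-trimethoxyphenyl)silane F4. Ortho-lithiation between the two methoxy groups (n-BuLi/TMEDA), B(OMe)3 and buffered H2O2 give 2,3,6-trimethoxy-5-(trimethylsilyl)phenol F5. Pivaloylation as in step 2 gives 2,3,6-trimethoxy-5-(trimethylsilyl)phenyl pivalate F6. Ipso-iododesilylation with ICl (CH2Cl2, −78 to 0 °C) should give 6.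

Step 6. Methanolysis of the doubly ortho-flanked pivalate could be sluggish, and alkoxide attack at C2 could open the pyranone ring. The fallback sets out from 4 and comes back at 12, carrying a more labile ester through the route. Acetylation of 4 (Ac2O, pyridine) gives 2,3,6-trimethoxyphenyl acetate F7. Iodination as in step 3 gives 3-iodo-2,5,6-trimethoxyphenyl acetate F8. Zincation of 9 and Negishi coupling as in step 5 give 3-(5,6,7,8-tetramethoxy-4-oxo-4H-chromen-2-yl)-2,5,6-trimethoxyphenyl acetate F9. Cleavage with catalytic K2CO3 in MeOH at 0 °C should give 12.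

Further compounds
F1 | step 5 | [3-(pivaloyloxy)-2,4,5-trimethoxyphenyl]boronic acid | COc1cc(B(O)O)c(OC)c(OC(=O)C(C)(C)C)c1OC
F2 | step 5 | 3-(5,6,7,8-tetramethoxy-4-oxochroman-2-yl)-2,5,6-trimethoxyphenyl pivalate (racemic) | COc1cc(C2CC(=O)c3c(OC)c(OC)c(OC)c(OC)c3O2)c(OC)c(OC(=O)C(C)(C)C)c1OC
F3 | step 3 | 1-bromo-2,4,5-trimethoxybenzene | COc1cc(OC)c(OC)cc1Br
F4 | step 3 | trimethyl(2,4,5-trimethoxyphenyl)silane | COc1cc(OC)c(OC)cc1[Si](C)(C)C
F5 | step 3 | 2,3,6-trimethoxy-5-(trimethylsilyl)phenol | COc1c(O)c(OC)c(OC)cc1[Si](C)(C)C
F6 | step 3 | 2,3,6-trimethoxy-5-(trimethylsilyl)phenyl pivalate | COc1c(OC(=O)C(C)(C)C)c(OC)c(OC)cc1[Si](C)(C)C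
F7 | step 6 | 2,3,6-trimethoxyphenyl acetate | COc1ccc(OC)c(OC(C)=O)c1OC
F8 | step 6 | 3-iodo-2,5,6-trimethoxyphenyl acetate | COc1cc(I)c(OC)c(OC(C)=O)c1OC
F9 | step 6 | 3-(5,6,7,8-tetramethoxy-4-oxo-4H-chromen-2-yl)-2,5,6-trimethoxyphenyl acetate | COc1cc(-c2cc(=O)c3c(OC)c(OC)c(OC)c(OC)c3o2)c(OC)c(OC(C)=O)c1OC
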